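**Retrosynthetic overview**
1. Target 13 ⇐ C7 ketone 12 (axial hydride gives 7β-OH) ⇐ 6α-hydroxy ketol 11 (angeloylation) ⇐ ketol 10 (α-face enolate hydroxylation at C6) ⇐ 7α,8α-diol 9.
2. The (12E)-diene of 9 ⇐ 12-yne 6 + vinyl bromide (C13–C14, syn-hydrozirconation/Negishi); the 7α,8α-diol ⇐ Δ7 alkene 5 (OsO4, α-face).
3. Key disconnection C11–C12, not the usual C12=C13 olefination of the sclareolide lactol: enyne 5 ⇐ redox-active ester of acid 3 + propynyl nucleophile. C11, the enolisable α-carbon and a natural donor site, is used with reversed polarity as an alkyl radical/acceptor equivalent while the lactone carbonyl carbon leaves as CO2.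
4. Acid 3 ⇐ (+)-sclareolide 1 by eliminative lactone opening.
5. No ring is formed: the trans-decalin (rings A and B) with C5, C9 and C10 comes intact from sclareolide.

Assumption: the target is (5S,6R,7S,8S,9R,10S), i.e. 6α-angeloyloxy-(12E)-labda-12,14-diene-7β,8α-diol of the normal (sclareol) series; bought coupling partners (prop-1-ynylmagnesium bromide, vinyl bromide, angelic acid) are listed as reagents, and only sclareolide and what is made from it are numbered.

**Step 1**
Reactants: 1 (+)-sclareolide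
Product: 2 methyl 13,14,15,16-tetranorlabd-7-en-12-oate
Conditions: conc. H2SO4, MeOH, rt, 48 h; AgNO3–SiO2 chromatography
Reagents that add atoms: methanol, CO
Why: Acid-mediated alkyl–oxygen ionisation of the tertiary lactone gives the C8 cation, E1 loss of H-7 gives the Δ7 alkene (expected major isomer, Δ8(17)/Δ8(9) isomers removed on AgNO3–silica) and Fischer esterification stops relactonisation; no stereocentre is made and C5, C9, C10 are untouched.

**Step 2**
Reactants: 2 methyl 13,14,15,16-tetranorlabd-7-en-12-oate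
Product: 3 13,14,15,16-tetranorlabd-7-en-12-oic acid
Conditions: KOH, MeOH/H2O, reflux; then 1 M HCl to pH 4, 0 °C
Reagents that add atoms: potassium hydroxide, [K+].[OH-]
Why: Plain ester saponification; the cold, weakly acidic work-up avoids relactonisation of the γ,δ-unsaturated acid.

**Step 3**
Reactants: 3 13,14,15,16-tetranorlabd-7-en-12-oic acid
Product: 5 14,15-dinorlabd-7-en-12-yne, via TCNHPI redox-active ester 4 (not isolated)
Conditions: N-hydroxytetrachlorophthalimide (TCNHPI), DIC, DMAP (cat.), CH2Cl2, rt, silica plug; then MeC≡CMgBr (3 equiv), FeBr2·H2O (20 mol %), THF/NMP, −15 °C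
Reagents that add atoms: prop-1-ynylmagnesium bromide, CC#C[Mg]Br
Why: Iron-catalysed decarboxylative alkynylation of a redox-active ester: single-electron reduction of 4 expels CO2 and the imide to give the primary C11 radical, which is captured at the iron acetylide, so the innately nucleophilic α-carbon C11 is joined with reversed polarity to the nucleophilic acetylide carbon; no stereocentre is formed and C9 is not touched.

**Step 4**
Reactants: 5 14,15-dinorlabd-7-en-12-yne
Product: 6 14,15-dinorlabd-12-yne-7α,8α-diol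
Conditions: K2OsO4·2H2O (5 mol %), NMO, MeSO2NH2, acetone/t-BuOH/H2O, rt→35 °C; Na2SO3
Reagents that add atoms: N-methylmorpholine N-oxide, C[N+]1([O-])CCOCC1; water, O
Why: Upjohn dihydroxylation adds syn to the electron-rich Δ7 alkene from the α-face (the β-face is shielded by the axial C10 methyl), setting 7α-OH and the sclareol-type 8α-OH/8β-CH3, while the internal alkyne is inert to OsO4.

**Step 5**
Reactants: 6 14,15-dinorlabd-12-yne-7α,8α-diol
Product: 9 (12E)-labda-12,14-diene-7α,8α-diol, via alkenylzirconocene chloride 7 (not isolated), via alkenylzinc chloride 8 (not isolated)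
Conditions: Cp2Zr(H)Cl (4 equiv, the excess covers the two OH groups), THF, 45 °C; then ZnCl2, Pd(PPh3)4 (5 mol %), CH2=CHBr, THF, rt
Reagents that add atoms: vinyl bromide, C=CBr
Why: Schwartz hydrozirconation adds H and Zr syn with Zr at the less hindered methyl-bearing C13 (thermodynamic regiochemistry with excess reagent), and Negishi coupling (Zr→Zn→Pd) with vinyl bromide proceeds with retention, so the vinyl group ends trans to C11, which is the (12E) diene.

**Step 6**
Reactants: 9 (12E)-labda-12,14-diene-7α,8α-diol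
Product: 10 (12E)-8α-hydroxylabda-12,14-dien-7-one
Conditions: Dess–Martin periodinane, CH2Cl2, 0 °C→rt
Reagents that add atoms: none
Why: Dess–Martin oxidation of the secondary axial 7α-OH; the tertiary 8α-OH and the diene do not react.

**Step 7**
Reactants: 10 (12E)-8α-hydroxylabda-12,14-dien-7-one
Product: 11 (12E)-6α,8α-dihydroxylabda-12,14-dien-7-one
Conditions: KHMDS (2.4 equiv), THF, −78 °C; 2-(phenylsulfonyl)-3-phenyloxaziridine (1.3 equiv), −78 °C; AcOH
Reagents that add atoms: 2-(phenylsulfonyl)-3-phenyloxaziridine (Davis reagent), O=S(=O)(N1OC1c1ccccc1)c1ccccc1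
Why: Davis oxidation of the potassium enolate (only C6 is enolisable because C8 is quaternary); the oxaziridine attacks C6 from the α-face because the β-face carries three syn-axial methyls (C4β, C10, C8β), giving the equatorial 6α-OH.

**Step 8**
Reactants: 11 (12E)-6α,8α-dihydroxylabda-12,14-dien-7-one
Product: 12 (12E)-8α-hydroxy-7-oxolabda-12,14-dien-6α-yl (Z)-2-methylbut-2-enoate
Conditions: angelic acid, 2,4,6-Cl3C6H2COCl, Et3N (1:1:1, mixed anhydride pre-formed, no DMAP), toluene, rt; then 11, 80 °C
Reagents that add atoms: angelic acid, C/C=C(/C)C(=O)O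
Why: Yamaguchi-type mixed-anhydride acylation without nucleophilic catalyst transfers the angeloyl group without Z→E isomerisation to the tiglate; only the secondary 6α-OH reacts, the tertiary 8α-OH is inert.

**Step 9**
Reactants: 12 (12E)-8α-hydroxy-7-oxolabda-12,14-dien-6α-yl (Z)-2-methylbut-2-enoate
Product: 13 (12E)-7β,8α-dihydroxylabda-12,14-dien-6α-yl (Z)-2-methylbut-2-enoate (target)
Conditions: NaBH4, CeCl3·7H2O, MeOH, −40 °C; AcOH
Reagents that add atoms: none
Why: Luche-type borohydride reduction: hydride attacks C7 axially from the α-face (the β-face is shielded by the axial 8β- and 10β-methyls), giving the equatorial 7β-OH; low temperature suppresses 6→7 acyl migration and leaves the angelate and diene alone.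

**Compound list**
1 | (+)-sclareolide, (3aR,5aS,9aS,9bR)-3a,6,6,9a-tetramethyldecahydronaphtho[2,1-b]furan-2(1H)-one | O=C3C[C@H]1[C@](C)(O3)CC[C@H]2C(C)(C)CCC[C@@]21C | starting material
2 | methyl 13,14,15,16-tetranorlabd-7-en-12-oate (5α-H, 9β-CH2CO2Me, 10β-CH3) | COC(=O)C[C@H]1C(C)=CC[C@H]2C(C)(C)CCC[C@@]21C | intermediate
3 | 13,14,15,16-tetranorlabd-7-en-12-oic acid | OC(=O)C[C@H]1C(C)=CC[C@H]2C(C)(C)CCC[C@@]21C | intermediate
4 | tetrachlorophthalimido ester of 3 (TCNHPI redox-active ester) | O=C(C[C@H]1C(C)=CC[C@H]2C(C)(C)CCC[C@@]21C)ON1C(=O)c2c(Cl)c(Cl)c(Cl)c(Cl)c2C1=O | intermediate (not isolated)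
5 | 14,15-dinorlabd-7-en-12-yne (9β-but-2-ynyl) | CC#CC[C@H]1C(C)=CC[C@H]2C(C)(C)CCC[C@@]21C | intermediate
6 | 14,15-dinorlabd-12-yne-7α,8α-diol | CC#CC[C@H]1[C@](C)(O)[C@H](O)C[C@H]2C(C)(C)CCC[C@@]21C | intermediate
7 | (12E)-13-[chlorobis(cyclopentadienyl)zirconio]-14,15-dinorlabd-12-ene-7α,8α-diol (Cp drawn η1, OH drawn free) | C/C(=C\C[C@H]1[C@](C)(O)[C@H](O)C[C@H]2C(C)(C)CCC[C@@]21C)[Zr](Cl)(C1C=CC=C1)C1C=CC=C1 | intermediate (not isolated)
8 | (12E)-13-(chlorozincio)-14,15-dinorlabd-12-ene-7α,8α-diol | C/C(=C\C[C@H]1[C@](C)(O)[C@H](O)C[C@H]2C(C)(C)CCC[C@@]21C)[Zn]Cl | intermediate (not isolated)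
9 | (12E)-labda-12,14-diene-7α,8α-diol | C=C/C(C)=C/C[C@H]1[C@](C)(O)[C@H](O)C[C@H]2C(C)(C)CCC[C@@]21C | intermediate
10 | (12E)-8α-hydroxylabda-12,14-dien-7-one | C=C/C(C)=C/C[C@H]1[C@](C)(O)C(=O)C[C@H]2C(C)(C)CCC[C@@]21C | intermediate
11 | (12E)-6α,8α-dihydroxylabda-12,14-dien-7-one | C=C/C(C)=C/C[C@H]1[C@](C)(O)C(=O)[C@H](O)[C@H]2C(C)(C)CCC[C@@]21C | intermediate
12 | (12E)-8α-hydroxy-7-oxolabda-12,14-dien-6α-yl (Z)-2-methylbut-2-enoate | C=C/C(C)=C/C[C@H]1[C@](C)(O)C(=O)[C@H](OC(=O)/C(C)=C\C)[C@H]2C(C)(C)CCC[C@@]21C | intermediate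
13 | (12E)-7β,8α-dihydroxylabda-12,14-dien-6α-yl (Z)-2-methylbut-2-enoate, (5S,6R,7S,8S,9R,10S) | C=C/C(C)=C/C[C@H]1[C@](C)(O)[C@@H](O)[C@H](OC(=O)/C(C)=C\C)[C@H]2C(C)(C)CCC[C@@]21C | target

**Totals**
Total steps: 9. Longest linear sequence: 9 (fully linear from 1, no protecting groups).

**Three steps most likely to fail**

Step 3 (decarboxylative alkynylation). The Grignard reagent may attack the acyl carbon of 4, and the homoallylic C11 radical may rearrange through the cyclopropylcarbinyl radical. The fallback keeps the lactone carbon instead of excising it. It sets out from ester 2: DIBAL-H (CH2Cl2, −78 °C) gives 13,14,15,16-tetranorlabd-7-en-12-al F1, Ohira–Bestmann homologation (dimethyl (1-diazo-2-oxopropyl)phosphonate, K2CO3, MeOH) gives the terminal alkyne 14,15,16-trinorlabd-7-en-12-yne F2, and n-BuLi/MeI methylation comes back to the route at 5 (one step longer).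

Step 5 (hydrozirconation/vinylation on the free diol). The regiochemistry of Zr addition may be incomplete, and the O-zirconated diol may slow the Zr→Zn→Pd transfer. The fallback moves the hydrometalation ahead of the diol and reverses the polarity of the coupling. It sets out from enyne 5: Cp2Zr(H)Cl then I2 gives (12E)-13-iodo-14,15-dinorlabda-7,12-diene F3, OsO4/NMO (the iodoalkene is deactivated) gives (12E)-13-iodo-14,15-dinorlabd-12-ene-7α,8α-diol F4, and Suzuki–Miyaura coupling with potassium vinyltrifluoroborate (PdCl2(dppf), Cs2CO3, THF/H2O) comes back at 9 (one step longer).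

Step 7 (C6 hydroxylation of the ketol dianion). Possible problems are imino-aldol capture of the sulfonimine, over-oxidation and base-induced ketol transposition. The fallback transfers an acyloxy group instead of a hydroxyl. It sets out from 10: the potassium enolate is treated with dibenzoyl peroxide (THF, −78 °C) to give (12E)-8α-hydroxy-7-oxolabda-12,14-dien-6α-yl benzoate F5 (same α-face approach), and K2CO3/MeOH methanolysis at 0 °C comes back at 11.

**Further compounds**
F1 | step 3 | 13,14,15,16-tetranorlabd-7-en-12-al | O=CC[C@H]1C(C)=CC[C@H]2C(C)(C)CCC[C@@]21C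
F2 | step 3 | 14,15,16-trinorlabd-7-en-12-yne | C#CC[C@H]1C(C)=CC[C@H]2C(C)(C)CCC[C@@]21C
F3 | step 5 | (12E)-13-iodo-14,15-dinorlabda-7,12-diene | C/C(I)=C\C[C@H]1C(C)=CC[C@H]2C(C)(C)CCC[C@@]21C
F4 | step 5 | (12E)-13-iodo-14,15-dinorlabd-12-ene-7α,8α-diol | C/C(I)=C\C[C@H]1[C@](C)(O)[C@H](O)C[C@H]2C(C)(C)CCC[C@@]21C
F5 | step 7 | (12E)-8α-hydroxy-7-oxolabda-12,14-dien-6α-yl benzoate | C=C/C(C)=C/C[C@H]1[C@](C)(O)C(=O)[C@H](OC(=O)c3ccccc3)[C@H]2C(C)(C)CCC[C@@]21C
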